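The quinone ring is cut between C4 and C5. Its C1(=O)–C2(OH)–C3(docosyl)–C4(=O) segment is a four-carbon array that a squaric ester already contains, and C5(OMe)=C6H is attached to C1 as a (Z)-2-methoxyvinyl group. Heating the resulting 4-alkenyl-4-hydroxycyclobutenone opens the four-membered ring to a dienylketene and recloses it by 6π electrocyclisation, which forms the C4–C5 bond and delivers the fully substituted six-membered ring as a hydroquinone in one operation. The precursor is racemic 3-tert-butoxy-2-docosyl-4-hydroxy-4-[(Z)-2-methoxyvinyl]cyclobut-2-en-1-one; oxidation to the quinone and acidolysis of the tert-butyl ether finish the synthesis.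

Key step: step 4

Remark: the side chain is read as n-docosyl (22 carbons) and the target has no stereocentre; the carbinol centre of the precursor is racemic and is destroyed in the key step.
Remark: the methoxyvinyl unit has to be delivered as the 2-lithio (β) reagent. Direct metalation of methyl vinyl ether gives the 1-lithio isomer, which would place the methoxy group on C6, so the (Z)-2-bromovinyl ether is made first.

Step 1
Reactants: 1 1-bromodocosane; 2 di-tert-butyl squarate (3,4-di-tert-butoxycyclobut-3-ene-1,2-dione)
Product: 6 3-tert-butoxy-4-docosylcyclobut-3-ene-1,2-dione, via docosylmagnesium bromide 3 (not isolated), via bromomagnesium cyclobutenolate 4 (not isolated), via tertiary trifluoroacetate 5 (not isolated)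
Conditions: Mg, THF, 45 °C; then 2, THF, −78 to −30 °C; then (CF3CO)2O, −78 to −40 °C; cold aq. NaHCO3
Reagents that add atoms: none
Why: Grignard 1,2-addition to one of the two equivalent carbonyls of the squarate, followed by O-trifluoroacetylation of the alkoxide, lets the carbinol oxygen leave as trifluoroacetate, and the resulting cyclobutenyl cation is stabilised by the tert-butoxy oxygen at its far end and sheds that tert-butyl group as isobutene to unveil the second carbonyl (addition/anhydride-induced carbonyl transposition of squaric esters).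

Step 2
Reactants: 7 methyl vinyl ether
Product: 9 (Z)-1-bromo-2-methoxyethene, via 1,2-dibromo-1-methoxyethane 8 (not isolated)
Conditions: Br2, pentane, −78 °C; concentrate; PhNEt2, 95 °C; distil, then redistil
Reagents that add atoms: bromine, BrBr
Why: Bromine adds across the enol ether to give the α-bromo ether 8, from which the amine removes HBr (labile α-bromide out, proton from the CH2Br carbon) to give the 2-bromovinyl ether, whose Z isomer is expected to predominate and is enriched by distillation (bromination–dehydrobromination of a vinyl ether).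

Step 3
Reactants: 9 (Z)-1-bromo-2-methoxyethene; 6 3-tert-butoxy-4-docosylcyclobut-3-ene-1,2-dione
Product: 12 3-tert-butoxy-2-docosyl-4-hydroxy-4-[(Z)-2-methoxyvinyl]cyclobut-2-en-1-one (racemic), via (Z)-2-methoxyvinyllithium 10 (not isolated), via lithium alkoxide 11 (not isolated)
Conditions: t-BuLi (2 equiv per 9), THF–Et2O, −78 °C; then 6, THF, −78 °C; aq. NaHCO3 at −78 °C; Et3N-deactivated silica or used crude
Reagents that add atoms: none
Why: Bromine–lithium exchange with retention of the Z geometry gives the oxygen-coordinated β-lithio enol ether, which adds 1,2 to the ketone-type carbonyl of 6 (the one next to the tert-butoxy-bearing carbon, the other being a deactivated vinylogous ester), so that the carbinol centre forms without control as a racemate that step 4 destroys, and the non-acidic quench should keep the β-methoxyvinyl carbinol from allylic transposition.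

Step 4
Reactants: 12 3-tert-butoxy-2-docosyl-4-hydroxy-4-[(Z)-2-methoxyvinyl]cyclobut-2-en-1-one
Product: 15 2-tert-butoxy-3-docosyl-5-methoxybenzene-1,4-diol, via dienylketene 13 (not isolated), via cyclohexadienone 14 (not isolated)
Conditions: degassed toluene (0.02 M), 110 °C, Ar, base-washed glassware
Reagents that add atoms: none
Why: Thermal conrotatory 4π opening cleaves the C(=O)–C(OH) bond of the cyclobutenone and gives dienylketene 13, in which the ketene carbon (C4 of the target) and the methoxy-bearing vinyl terminus (C5) are the ends of a 6π array. Thermal disrotatory 6π electrocyclisation then forms the C4–C5 bond and closes the six-membered carbocycle as cyclohexadienone 14, whose enolisation gives the aromatic hydroquinone 15; the closest known reaction type is the Moore rearrangement of 4-alkenyl-4-hydroxycyclobutenones. No stereocentre persists, because the carbinol centre is lost on ring opening and the sp3 carbon C5 of 14 is erased by tautomerisation. The step needs torquoselectivity, namely outward rotation of the hydroxyl so that the vinyl group ends up cis to the ketene, and the donor character of that hydroxyl secures it. Constitution is already fixed by the regiochemistry of step 3, and an alkenyl partner leaves only the six-membered closure open. The inward-pointing Z methoxy group should be tolerated because closure onto the sp ketene carbon has a low barrier, and the vinyl geometry is erased on aromatisation.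

Step 5
Reactants: 15 2-tert-butoxy-3-docosyl-5-methoxybenzene-1,4-diol
Product: 16 2-tert-butoxy-3-docosyl-5-methoxycyclohexa-2,5-diene-1,4-dione
Conditions: Ag2O, Na2SO4, Et2O, rt
Reagents that add atoms: none
Why: Ag2O dehydrogenates the electron-rich para-hydroquinone to the para-quinone under neutral conditions, which should leave the acid-labile tert-butyl ether and the methyl ether untouched (hydroquinone oxidation).

Step 6
Reactants: 16 2-tert-butoxy-3-docosyl-5-methoxycyclohexa-2,5-diene-1,4-dione
Product: 17 3-docosyl-2-hydroxy-5-methoxycyclohexa-2,5-diene-1,4-dione (target)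
Conditions: CF3CO2H, CH2Cl2, 0 °C to rt
Reagents that add atoms: none
Why: Acidolysis of the tert-butyl vinylogous ester proceeds by loss of the tert-butyl cation as isobutene and unmasks the C2 hydroxyl, whereas the C5 methyl vinylogous ester cannot ionise and should survive brief exposure to anhydrous acid (tert-butyl ether cleavage).

Compound list
1 | 1-bromodocosane | CCCCCCCCCCCCCCCCCCCCCCBr | starting material
2 | di-tert-butyl squarate (3,4-di-tert-butoxycyclobut-3-ene-1,2-dione) | CC(C)(C)OC1=C(OC(C)(C)C)C(=O)C1=O | starting material
3 | docosylmagnesium bromide | CCCCCCCCCCCCCCCCCCCCCC[Mg]Br | intermediate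
4 | bromomagnesium 2,3-di-tert-butoxy-1-docosyl-4-oxocyclobut-2-en-1-olate (racemic) | CCCCCCCCCCCCCCCCCCCCCCC1(O[Mg]Br)C(OC(C)(C)C)=C(OC(C)(C)C)C1=O | intermediate
5 | 2,3-di-tert-butoxy-1-docosyl-4-oxocyclobut-2-en-1-yl trifluoroacetate (racemic) | CCCCCCCCCCCCCCCCCCCCCCC1(OC(=O)C(F)(F)F)C(OC(C)(C)C)=C(OC(C)(C)C)C1=O | intermediate
6 | 3-tert-butoxy-4-docosylcyclobut-3-ene-1,2-dione | CCCCCCCCCCCCCCCCCCCCCCC1=C(OC(C)(C)C)C(=O)C1=O | intermediate
7 | methyl vinyl ether | COC=C | starting material
8 | 1,2-dibromo-1-methoxyethane (racemic) | COC(Br)CBr | intermediate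
9 | (Z)-1-bromo-2-methoxyethene | CO/C=C\Br | intermediate
10 | (Z)-2-methoxyvinyllithium | CO/C=C\[Li] | intermediate
11 | lithium 2-tert-butoxy-3-docosyl-1-[(Z)-2-methoxyvinyl]-4-oxocyclobut-2-en-1-olate (racemic) | CCCCCCCCCCCCCCCCCCCCCCC1=C(OC(C)(C)C)C(O[Li])(/C=C\OC)C1=O | intermediate
12 | 3-tert-butoxy-2-docosyl-4-hydroxy-4-[(Z)-2-methoxyvinyl]cyclobut-2-en-1-one (racemic) | CCCCCCCCCCCCCCCCCCCCCCC1=C(OC(C)(C)C)C(O)(/C=C\OC)C1=O | intermediate
13 | (3Z,5Z)-3-tert-butoxy-2-docosyl-4-hydroxy-6-methoxyhexa-1,3,5-trien-1-one | CCCCCCCCCCCCCCCCCCCCCCC(=C=O)/C(OC(C)(C)C)=C(/O)\C=C/OC | intermediate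
14 | 3-tert-butoxy-2-docosyl-4-hydroxy-6-methoxycyclohexa-2,4-dien-1-one (racemic) | CCCCCCCCCCCCCCCCCCCCCCC1=C(OC(C)(C)C)C(O)=CC(OC)C1=O | intermediate
15 | 2-tert-butoxy-3-docosyl-5-methoxybenzene-1,4-diol | CCCCCCCCCCCCCCCCCCCCCCc1c(OC(C)(C)C)c(O)cc(OC)c1O | intermediate
16 | 2-tert-butoxy-3-docosyl-5-methoxycyclohexa-2,5-diene-1,4-dione | CCCCCCCCCCCCCCCCCCCCCCC1=C(OC(C)(C)C)C(=O)C=C(OC)C1=O | intermediate
17 | 3-docosyl-2-hydroxy-5-methoxycyclohexa-2,5-diene-1,4-dione | CCCCCCCCCCCCCCCCCCCCCCC1=C(O)C(=O)C=C(OC)C1=O | target

Total step count: 6. Longest linear sequence: 5 steps (steps 1, 3, 4, 5, 6; the branch through step 2 is equally long).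

Steps most likely to fail

1. Step 4 (key step). Ionisation of the tertiary carbinol, which is allylic to an enol ether, could lead to allylic transposition toward an unsaturated aldehyde before the ring opens. Loss of isobutene on heating is a second possible diversion, and a slow closure could let the ketene oligomerise. The fallback sets out from lithium alkoxide 11 in the flask of step 3. Quenching it with Me3SiCl at −78 °C instead of bicarbonate should give 3-tert-butoxy-2-docosyl-4-[(Z)-2-methoxyvinyl]-4-(trimethylsilyloxy)cyclobut-2-en-1-one F1, which is far less prone to ionise. Thermolysis in toluene or p-xylene should follow the same opening and closure and give the mono-silylated hydroquinone 3-tert-butoxy-2-docosyl-6-methoxy-4-(trimethylsilyloxy)phenol F2, which is protected against air oxidation. K2CO3 in MeOH then removes the silyl group, and the route is rejoined at 15.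

2. Step 3. The vinyllithium may lose lithium methoxide by β-elimination before it adds, some attack may occur at the vinylogous-ester carbonyl, and the adduct may undergo acid-triggered allylic transposition during isolation. The fallback sets out from 6. Lithium methoxyacetylide F3, generated in THF from chloroacetaldehyde dimethyl acetal and three equivalents of LiNEt2, is a robust nucleophile and should add to the same carbonyl to give lithium 2-tert-butoxy-3-docosyl-1-(methoxyethynyl)-4-oxocyclobut-2-en-1-olate F4. Aqueous quench gives 3-tert-butoxy-2-docosyl-4-hydroxy-4-(methoxyethynyl)cyclobut-2-en-1-one F5. cis-Selective semihydrogenation (H2, Pd/CaCO3 poisoned with Pb(OAc)2, quinoline, EtOAc) should then give the Z enol ether, and the route is rejoined at 12.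

3. Step 1. The long-chain Grignard reagent may add sluggishly or twice because of its poor solubility in the cold, and the trifluoroacetic acid released in the one-pot rearrangement may cleave the remaining tert-butyl ether. The fallback sets out from 1 and uses a lithium reagent and a two-stage sequence. Halide exchange (NaI, acetone, reflux) gives 1-iododocosane F6, and iodine–lithium exchange (t-BuLi, pentane–Et2O, −78 °C) gives docosyllithium F7. Addition to 2 in THF at −78 °C gives lithium 2,3-di-tert-butoxy-1-docosyl-4-oxocyclobut-2-en-1-olate F8, and a water quench gives the isolable carbinol 2,3-di-tert-butoxy-4-docosyl-4-hydroxycyclobut-2-en-1-one F9. Treating F9 separately with (CF3CO)2O and 2,6-lutidine in CH2Cl2 at −78 °C effects the rearrangement under buffered conditions through 5, and the route is rejoined at 6.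

Further compounds
F1 | step 4 | 3-tert-butoxy-2-docosyl-4-[(Z)-2-methoxyvinyl]-4-(trimethylsilyloxy)cyclobut-2-en-1-one (racemic) | CCCCCCCCCCCCCCCCCCCCCCC1=C(OC(C)(C)C)C(O[Si](C)(C)C)(/C=C\OC)C1=O
F2 | step 4 | 3-tert-butoxy-2-docosyl-6-methoxy-4-(trimethylsilyloxy)phenol | CCCCCCCCCCCCCCCCCCCCCCc1c(OC(C)(C)C)c(O[Si](C)(C)C)cc(OC)c1O
F3 | step 3 | lithium methoxyacetylide | COC#C[Li]
F4 | step 3 | lithium 2-tert-butoxy-3-docosyl-1-(methoxyethynyl)-4-oxocyclobut-2-en-1-olate (racemic) | CCCCCCCCCCCCCCCCCCCCCCC1=C(OC(C)(C)C)C(O[Li])(C#COC)C1=O
F5 | step 3 | 3-tert-butoxy-2-docosyl-4-hydroxy-4-(methoxyethynyl)cyclobut-2-en-1-one (racemic) | CCCCCCCCCCCCCCCCCCCCCCC1=C(OC(C)(C)C)C(O)(C#COC)C1=O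
F6 | step 1 | 1-iododocosane | CCCCCCCCCCCCCCCCCCCCCCI
F7 | step 1 | docosyllithium | CCCCCCCCCCCCCCCCCCCCCC[Li]
F8 | step 1 | lithium 2,3-di-tert-butoxy-1-docosyl-4-oxocyclobut-2-en-1-olate (racemic) | CCCCCCCCCCCCCCCCCCCCCCC1(O[Li])C(OC(C)(C)C)=C(OC(C)(C)C)C1=O
F9 | step 1 | 2,3-di-tert-butoxy-4-docosyl-4-hydroxycyclobut-2-en-1-one (racemic) | CCCCCCCCCCCCCCCCCCCCCCC1(O)C(OC(C)(C)C)=C(OC(C)(C)C)C1=O
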